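Remark on the chemistry: the allyl group on ring A is treated as part of the carbon skeleton that passes through the ring closure, so the side chain is completed after ring C is formed. The atom mapping of the ring-closing pair 10 → 11 (ring A formyl carbon → C4, Claisen carbon → C8, phenoxy oxygen → O1) is self-consistent and needs no structural correction. The refinements concern how 10 is made, handled and cyclised: it is generated under non-basic conditions and used crude, the carbene is an electron-poor triazolylidene with substoichiometric weak base, and the ketol is oxidised by a neutral alcohol oxidation instead of base and air.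

## Structural features

The target 21 is a flavonol: ring A is fused through C4a–C8a to the 4-pyranone ring C, which carries a 4-methoxyphenyl ring B on C2 and a hydroxyl on C3; ring A carries hydroxyls on C5 and C7. C8, flanked by C8a (bearing O1) and the C7 phenol, carries the chain C1''H2–C2''H(OH)–C3''(CH3)=C4''H2. C2'' is the only stereocentre and is (S); it has no stereogenic neighbour, so its configuration must come from a reagent or catalyst. The fragile region is this chain: a secondary allylic alcohol next to a 1,1-disubstituted alkene, held ortho to the C7 phenol, so strong acid can close an ether ring onto C3'' or ionise C2''. The 3-hydroxy-4-pyranone enol and the electron-rich ring A are sensitive to oxidants. The real difficulties are placing the chain on C8 and not C6, building a 3-oxygenated ring C beside a C5 oxygen (where chalcone oxidation tends towards aurones), and setting C2'' far from any directing element. The key step exploits the C3(OH)–C4(=O) pair of ring C: two hydrogens lower it is an α-ketol, an acyloin whose C3–C4 bond can be formed between two formyl carbons, one on C4a of ring A and one on the carbon that becomes C2 of an aryl ether.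

## Logic of the disconnections

21 ⇒ 20. The three O–CH2 acetal bonds on O3, O5 and O7 are cut. The enol and the two phenols must be masked against base, hydride, organometallic and oxidising steps, and one kind of acetal allows a single final operation. Nothing is gained in skeleton, but all polarity problems are moved to the last step. The demand is an acid mild enough to spare C2''–OH and C3''=C4''.

20 ⇒ 19 ⇒ 18 ⇒ 16 + 17. First the C2''–H bond is cut (to the ketone 19 and its precursor alcohol 18), then C2''–C3''. C2'' is an isolated carbinol between an sp2-branched group and a methylene, a pattern suited to catalyst-controlled ketone reduction, and C2''–C3'' joins an aldehyde carbon to an alkenyl nucleophile. The stereocentre and three carbons are removed. The forward steps need addition of 17 to an enolisable aldehyde in the presence of the C4 carbonyl, and face-selective 1,2-reduction of 19.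

16 ⇒ 14. The formyl carbon is traced back to the internal carbon of an allyl group (the C2''=C3'' alkene carbon pair of 14 is cleaved in the forward direction). An allyl group is an inert latent acetaldehyde that survives every earlier step. The demand is cleavage of the terminal alkene without touching C2=C3 of ring C.

14 ⇒ 13 ⇒ 11 (through 12). The O3 acetal is removed, then hydrogen is added back across C2–C3. This exposes the α-ketol that the key step makes, and it shows that the two stereocentres of 11 are of no consequence. The forward oxidation must act on the C3 carbinol only and leave the allyl group and ring A alone.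

11 ⇒ 10. The C3–C4 bond is cut, opening ring C. This is the strategic cut: both carbons become formyl groups, O1–C2 is already in place, and the C3 oxygen and C4 carbonyl arise together. The forward step needs an acyl-anion equivalent made catalytically from one formyl group, adding to the other faster than enolisation or loss of the aryloxide.

10 ⇒ 9 ⇒ 8 ⇒ 6 + 7. Two redox adjustments (dialdehyde from diol, diol from ester-aldehyde) precede the cut of the O1–C2 ether bond. The ester is the stable, easily alkylated form of the fragile α-aryloxy aldehyde. The cut separates ring B with C2 and C3 (in 7) from ring A (in 6). The forward alkylation must succeed on a hindered, chelated phenol, and the dialdehyde must be formed without base.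

6 ⇒ 4 (through 5) ⇒ 2 + 3 ⇒ 1. The C8–C1'' bond (C3–CH2 in 6) is cut by a retro-Claisen step to an O-allyl ether, then the O–allyl bond and the two acetal O–C bonds. The sigmatropic shift can only go to the one free ortho carbon, so the chain position is fixed, and the oxygen it frees is the one that becomes O1. The demand is selective protection of two of the three hydroxyls of 1, which the hydrogen bond to the formyl group provides.

## Other disconnections considered

Alternative 1: ring A by cycloaddition onto a preformed ring C.
- **Cut:** C4a–C5 and C8–C8a.
- **Forward key step:** the sulfinyl pyranone A2 acts as dienophile towards the bis(silyloxy) ketene-acetal diene A3, which carries the protected side chain on its nucleophilic terminus. A [4+2] addition, a sulfoxide syn-elimination and loss of the ketal alkoxy group aromatise ring A to A1.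
- **In favour:** the plan is convergent. Diene polarity places the chain on C8. The stereocentre is brought in on a small fragment. The C5 and C7 phenols emerge free, so two protecting groups are saved.
- **Against:** a 4-pyranone C=C is a reluctant dienophile, and sulfinyl activation is established mainly for benzo-fused chromones. The diene terminus that must bond to C8a is substituted and the diene is moisture-sensitive. A2 needs a regiocontrolled synthesis of its own. A1 still needs acid and fluoride to unmask.
- **Comparison:** on structure it is the equal of the chosen plan for C8 regiocontrol and the better for convergence and for setting C2'' on a small molecule. On mechanism both hinge on one step without close precedent, a thermal pericyclic step there and a polar organocatalytic step here. On step economy its longest linear sequence should be shorter, but the total count over two fragments is likely similar.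

Alternative 2: Danheiser benzannulation of ring A.
- **Cut:** C7–C8, C4a–C8a and C6–C7.
- **Forward key step:** heating the cyclobutenone A6 with the chiral siloxyalkyne A5 starts a cascade (four-electron ring opening to a vinylketene, [2+2] addition, second ring opening, six-electron closure, tautomerisation) that ends in the phenol A4.
- **In favour:** the conditions are neutral and thermal, and the substitution pattern is fully regiospecific. The three ring A oxygens are all differentiated (free C7–OH, silyl ether on the future O1, ethyl ether on O5). The side chain and its stereocentre are installed before any heterocycle chemistry.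
- **Against:** only the arene is made. C4a acylation between two oxygen substituents, the whole of ring C and the C3 oxygen still lie ahead, all with the sensitive chain on board. The O5 ethyl ether must later be cleaved beside the ring B methyl ether, probably with a boron or aluminium Lewis acid that endangers the allylic system. A5 needs an ynolate-based preparation.
- **Comparison:** on structure it equals the Claisen route in regiochemical certainty and is better in oxygen differentiation. On mechanism it is the better precedented key step. On step economy it is clearly worse, because it solves the easier half of the problem.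

Alternative 3: Matteson homologation with C2'' as a one-carbon linchpin.
- **Cut:** C1''–C2'' and C2''–C3''.
- **Forward key step:** the C8 benzylic boronic ester A8 of the (S,S)-configured dicyclohexylethanediol takes up LiCHCl2 and rearranges under ZnCl2 to the (R)-α-chloro boronate A9. Reagent 17 displaces chloride with inversion, and NaOH/H2O2 oxidation with retention gives A7, which is the same compound as 20.
- **In favour:** the diol-controlled 1,2-migration sets the stereocentre directly at the alcohol oxidation level, with no racemic alcohol, no enone and no reduction. One flask would replace steps 10 to 13.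
- **Against:** A8 needs a one-carbon boron handle on C8 of a finished flavonol, and installing it regioselectively (C8 against C6) lacks the certainty of the Claisen shift. Electron-rich benzylic boronates protodeboronate easily. LiCHCl2, the Grignard reagent and alkaline peroxide all meet the C4 carbonyl and the C2=C3 bond. The reaction is cryogenic and uses a costly auxiliary.
- **Comparison:** this alternative addresses the side chain only and would still need a ring C synthesis such as the chosen one. On stereocontrol and on the step count of the side chain it is the better. On access to its precursor and on functional-group risk it is the worse.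

Key step: step 7

## Route

Step 1
Reactants: 1 2,4,6-trihydroxybenzaldehyde
Product: 2 2-hydroxy-4,6-bis(methoxymethoxy)benzaldehyde
Conditions: MOMCl (2.2 equiv), iPr2NEt (2.5 equiv), CH2Cl2/DMF, 0 °C → rt
Reagents that add atoms: chloromethyl methyl ether, COCCl
Why: O-alkylation with an α-chloro ether (acetal protection); the para hydroxyl and one of the two equivalent ortho hydroxyls react, and the remaining ortho hydroxyl is locked in a hydrogen bond to the formyl oxygen and should stay free with a limited amount of reagent.

Step 2
Reactants: 2 2-hydroxy-4,6-bis(methoxymethoxy)benzaldehyde; 3 allyl bromide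
Product: 4 2-(allyloxy)-4,6-bis(methoxymethoxy)benzaldehyde
Conditions: K2CO3, DMF, rt
Reagents that add atoms: none
Why: Williamson ether synthesis; carbonate in a dipolar aprotic solvent opens the chelate and the phenoxide displaces bromide from the reactive allylic halide.

Step 3
Reactants: 4 2-(allyloxy)-4,6-bis(methoxymethoxy)benzaldehyde
Product: 6 3-allyl-2-hydroxy-4,6-bis(methoxymethoxy)benzaldehyde, via ortho-dienone 5 (not isolated)
Conditions: PhNEt2, 190 °C, sealed tube, argon
Reagents that add atoms: none
Why: aromatic Claisen rearrangement; the [3,3] shift can only reach the one unsubstituted ortho carbon, and dienone 5 tautomerises to the hydrogen-bonded salicylaldehyde, which fixes the allyl group next to the oxygen that becomes O1; acetals and the formyl group tolerate neutral heating.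

Step 4
Reactants: 6 3-allyl-2-hydroxy-4,6-bis(methoxymethoxy)benzaldehyde; 7 methyl 2-bromo-2-(4-methoxyphenyl)acetate (racemic)
Product: 8 methyl 2-[2-allyl-6-formyl-3,5-bis(methoxymethoxy)phenoxy]-2-(4-methoxyphenyl)acetate (racemic)
Conditions: K2CO3, DMF, rt → 40 °C
Reagents that add atoms: none
Why: Williamson ether synthesis; the bromide is doubly activated (benzylic and α to an ester), so the hindered, chelated phenoxide should still alkylate under mild carbonate conditions that keep aldol addition of the product ester onto the formyl group slow and reversible.

Step 5
Reactants: 8 methyl 2-[2-allyl-6-formyl-3,5-bis(methoxymethoxy)phenoxy]-2-(4-methoxyphenyl)acetate (racemic)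
Product: 9 2-[2-allyl-6-(hydroxymethyl)-3,5-bis(methoxymethoxy)phenoxy]-2-(4-methoxyphenyl)ethan-1-ol (racemic)
Conditions: LiAlH4, THF, 0 °C; H2O/aq. NaOH work-up
Reagents that add atoms: none
Why: hydride reduction of the ester and the aldehyde to the diol; no hydride stops an ester at the aldehyde while sparing a free aryl aldehyde, so both carbons are taken to the alcohol level and raised together in step 6; aryl ethers, acetals and the alkene are inert.

Step 6
Reactants: 9 2-[2-allyl-6-(hydroxymethyl)-3,5-bis(methoxymethoxy)phenoxy]-2-(4-methoxyphenyl)ethan-1-ol (racemic)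
Product: 10 3-allyl-2-[1-(4-methoxyphenyl)-2-oxoethoxy]-4,6-bis(methoxymethoxy)benzaldehyde (racemic)
Conditions: Dess–Martin periodinane (2.6 equiv), CH2Cl2, 0 °C → rt; crude product used at once
Reagents that add atoms: none
Why: Dess–Martin oxidation of both primary alcohols; it stops at the aldehyde and involves no base, so the enolisable α-aryl-α-aryloxy aldehyde is not exposed to enolising conditions before the carbene step.

Step 7
Reactants: 10 3-allyl-2-[1-(4-methoxyphenyl)-2-oxoethoxy]-4,6-bis(methoxymethoxy)benzaldehyde (racemic)
Product: 11 8-allyl-3-hydroxy-5,7-bis(methoxymethoxy)-2-(4-methoxyphenyl)chroman-4-one (racemic diastereomer mixture)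
Conditions: 2-(pentafluorophenyl)-6,7-dihydro-5H-pyrrolo[2,1-c][1,2,4]triazol-2-ium tetrafluoroborate (20 mol%), Et3N (20 mol%), degassed CH2Cl2, 0 °C → rt, argon
Reagents that add atoms: none
Why: Proposed new method: the triazolylidene freed by the amine adds to a formyl group and proton transfer gives the acyl-anion equivalent (Breslow intermediate), which attacks the second formyl carbon within the same molecule; proton transfer and expulsion of the carbene leave the α-ketol, so C3–C4 forms and ring C closes by a 6-exo-trig addition. The closest known reaction type is the carbene-catalysed intramolecular crossed benzoin of salicylaldehyde-derived keto ethers to 3-hydroxychroman-4-ones, together with benzoin cyclisations of aliphatic dialdehydes; what has not been shown is the pairing of a hindered aryl aldehyde with an enolisable α-aryl-α-aryloxy aldehyde. No stereocentre has to be controlled: C2 is already racemic, C3 forms as a mixture, and both are erased in step 8. If the aliphatic formyl group is the donor instead of the crowded 2,6-dioxygenated ring A formyl group, the ketol forms with hydroxyl and carbonyl interchanged; this isomer shares its enediol with 11 and is oxidised to the same dione 12, so donor selectivity is not required. The selectivity that is required is ring closure ahead of two base-driven diversions: enolisation of the α-aryloxy aldehyde with reversible five-ring aldol addition onto the ring A formyl group, and expulsion of the ring A aryloxide from the carbene adduct of the α-aryloxy aldehyde (an internal redox leading to an aryl ester). The substrate answers the first through the six-membered transition state that holds the acceptor next to the acyl anion, and because the aldol is reversible while the ketol is a thermodynamic sink; the second is countered by the electron-poor N-pentafluorophenyl carbene, substoichiometric weak base, low temperature and the electron-donating acetal ethers, which make the aryloxide a poorer leaving group. Oxygen is excluded so that the acyl anion is not intercepted oxidatively.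

Step 8
Reactants: 11 8-allyl-3-hydroxy-5,7-bis(methoxymethoxy)-2-(4-methoxyphenyl)chroman-4-one (racemic diastereomer mixture)
Product: 13 8-allyl-3-hydroxy-5,7-bis(methoxymethoxy)-2-(4-methoxyphenyl)-4H-chromen-4-one, via chromane-3,4-dione 12 (not isolated)
Conditions: Dess–Martin periodinane (1.1 equiv), CH2Cl2, 0 °C → rt; aq. NaHCO3/Na2S2O3 work-up
Reagents that add atoms: none
Why: Dess–Martin oxidation of an α-ketol to the 1,2-dione; dione 12 has a C2–H that is benzylic, α to a ketone and α to O1, and should tautomerise at once to the aromatic 3-hydroxy-4-pyranone, removing both stereocentres; neutral conditions and only a slight excess of oxidant avoid base-induced ring contraction and further oxidation of the enol.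

Step 9
Reactants: 13 8-allyl-3-hydroxy-5,7-bis(methoxymethoxy)-2-(4-methoxyphenyl)-4H-chromen-4-one
Product: 14 8-allyl-3,5,7-tris(methoxymethoxy)-2-(4-methoxyphenyl)-4H-chromen-4-one
Conditions: MOMCl, iPr2NEt, CH2Cl2, 0 °C → rt
Reagents that add atoms: chloromethyl methyl ether, COCCl
Why: O-alkylation of the acidic enolic hydroxyl (acetal protection); it shields the enol from OsO4/NaIO4, the Grignard reagent, the periodinane and the borane in steps 10 to 13 and leaves one kind of protecting group for the end.

Step 10
Reactants: 14 8-allyl-3,5,7-tris(methoxymethoxy)-2-(4-methoxyphenyl)-4H-chromen-4-one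
Product: 16 2-[3,5,7-tris(methoxymethoxy)-2-(4-methoxyphenyl)-4-oxo-4H-chromen-8-yl]acetaldehyde, via vicinal diol 15 (not isolated)
Conditions: OsO4 (2 mol%), NaIO4 (4 equiv), 2,6-lutidine, dioxane/H2O 3:1, rt
Reagents that add atoms: osmium tetroxide, O=[Os](=O)(=O)=O; sodium periodate, [Na+].[O-]I(=O)(=O)=O
Why: Lemieux–Johnson oxidative cleavage; the monosubstituted alkene is dihydroxylated far faster than the tetrasubstituted, electronically deactivated C2=C3 bond, and periodate cleaves diol 15 to the arylacetaldehyde, which is used directly.

Step 11
Reactants: 16 2-[3,5,7-tris(methoxymethoxy)-2-(4-methoxyphenyl)-4-oxo-4H-chromen-8-yl]acetaldehyde; 17 isopropenylmagnesium bromide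
Product: 18 8-(2-hydroxy-3-methylbut-3-en-1-yl)-3,5,7-tris(methoxymethoxy)-2-(4-methoxyphenyl)-4H-chromen-4-one (racemic)
Conditions: LaCl3·2LiCl (30 mol%), THF, −78 °C; aq. NH4Cl
Reagents that add atoms: none
Why: Grignard 1,2-addition to an aldehyde; the lanthanum salt favours addition over enolisation of the arylacetaldehyde, and at −78 °C the C4 carbonyl, a vinylogous ester, should not compete; the new stereocentre is formed without control and is corrected in steps 12 and 13.

Step 12
Reactants: 18 8-(2-hydroxy-3-methylbut-3-en-1-yl)-3,5,7-tris(methoxymethoxy)-2-(4-methoxyphenyl)-4H-chromen-4-one (racemic)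
Product: 19 8-(3-methyl-2-oxobut-3-en-1-yl)-3,5,7-tris(methoxymethoxy)-2-(4-methoxyphenyl)-4H-chromen-4-one
Conditions: Dess–Martin periodinane (1.3 equiv), CH2Cl2, 0 °C
Reagents that add atoms: none
Why: Dess–Martin oxidation of a secondary allylic alcohol to the enone; the absence of base avoids enolisation at the doubly activated C1'' methylene and conjugate additions to the α-methylene ketone, which is carried on promptly.

Step 13
Reactants: 19 8-(3-methyl-2-oxobut-3-en-1-yl)-3,5,7-tris(methoxymethoxy)-2-(4-methoxyphenyl)-4H-chromen-4-one
Product: 20 8-[(2S)-2-hydroxy-3-methylbut-3-en-1-yl]-3,5,7-tris(methoxymethoxy)-2-(4-methoxyphenyl)-4H-chromen-4-one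
Conditions: (R)-2-methyl-CBS-oxazaborolidine [(3aR)-1-methyl-3,3-diphenyltetrahydro-1H,3H-pyrrolo[1,2-c][1,3,2]oxazaborole] (20 mol%), catecholborane (1.8 equiv), toluene, −78 °C; MeOH, then aqueous work-up
Reagents that add atoms: none
Why: Corey–Bakshi–Shibata reduction; the ketone binds to the ring boron with the α-branched sp2 isopropenyl group as the large substituent and the C1'' methylene as the small one, and hydride is delivered from the nitrogen-bound borane to the face that gives the (S)-carbinol with the (R)-catalyst, the mirror image of the acetophenone case with isopropenyl in the place of phenyl. Catecholborane at low temperature should leave the alkene and the C4 carbonyl untouched.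

Step 14
Reactants: 20 8-[(2S)-2-hydroxy-3-methylbut-3-en-1-yl]-3,5,7-tris(methoxymethoxy)-2-(4-methoxyphenyl)-4H-chromen-4-one
Product: 21 3,5,7-trihydroxy-8-[(2S)-2-hydroxy-3-methylbut-3-en-1-yl]-2-(4-methoxyphenyl)-4H-chromen-4-one
Conditions: aq. HCl (3 M)/MeOH 1:4, rt → 40 °C; NaHCO3 quench
Reagents that add atoms: none
Why: acid-catalysed acetal exchange with methanol removes the three phenol-type acetals; the alkene is deactivated towards protonation by the neighbouring hydroxyl and the secondary allylic alcohol does not ionise readily in dilute acid, so the side chain and its stereocentre should survive.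

## Compound list

1 | 2,4,6-trihydroxybenzaldehyde | O=Cc1c(O)cc(O)cc1O | starting material
2 | 2-hydroxy-4,6-bis(methoxymethoxy)benzaldehyde | COCOc1cc(O)c(C=O)c(OCOC)c1 | intermediate
3 | allyl bromide | C=CCBr | starting material
4 | 2-(allyloxy)-4,6-bis(methoxymethoxy)benzaldehyde | C=CCOc1cc(OCOC)cc(OCOC)c1C=O | intermediate
5 | 5-allyl-2,4-bis(methoxymethoxy)-6-oxocyclohexa-1,3-diene-1-carbaldehyde (ortho-dienone, racemic) | C=CCC1C(=O)C(C=O)=C(OCOC)C=C1OCOC | intermediate (not isolated)
6 | 3-allyl-2-hydroxy-4,6-bis(methoxymethoxy)benzaldehyde | C=CCc1c(OCOC)cc(OCOC)c(C=O)c1O | intermediate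
7 | methyl 2-bromo-2-(4-methoxyphenyl)acetate (racemic) | COC(=O)C(Br)c1ccc(OC)cc1 | starting material
8 | methyl 2-[2-allyl-6-formyl-3,5-bis(methoxymethoxy)phenoxy]-2-(4-methoxyphenyl)acetate (racemic) | C=CCc1c(OCOC)cc(OCOC)c(C=O)c1OC(C(=O)OC)c1ccc(OC)cc1 | intermediate
9 | 2-[2-allyl-6-(hydroxymethyl)-3,5-bis(methoxymethoxy)phenoxy]-2-(4-methoxyphenyl)ethan-1-ol (racemic) | C=CCc1c(OCOC)cc(OCOC)c(CO)c1OC(CO)c1ccc(OC)cc1 | intermediate
10 | 3-allyl-2-[1-(4-methoxyphenyl)-2-oxoethoxy]-4,6-bis(methoxymethoxy)benzaldehyde (racemic) | C=CCc1c(OCOC)cc(OCOC)c(C=O)c1OC(C=O)c1ccc(OC)cc1 | intermediate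
11 | 8-allyl-3-hydroxy-5,7-bis(methoxymethoxy)-2-(4-methoxyphenyl)chroman-4-one (racemic diastereomer mixture) | C=CCc1c(OCOC)cc(OCOC)c2c1OC(c1ccc(OC)cc1)C(O)C2=O | intermediate
12 | 8-allyl-5,7-bis(methoxymethoxy)-2-(4-methoxyphenyl)chromane-3,4-dione (racemic) | C=CCc1c(OCOC)cc(OCOC)c2c1OC(c1ccc(OC)cc1)C(=O)C2=O | intermediate (not isolated)
13 | 8-allyl-3-hydroxy-5,7-bis(methoxymethoxy)-2-(4-methoxyphenyl)-4H-chromen-4-one | C=CCc1c(OCOC)cc(OCOC)c2c(=O)c(O)c(-c3ccc(OC)cc3)oc12 | intermediate
14 | 8-allyl-3,5,7-tris(methoxymethoxy)-2-(4-methoxyphenyl)-4H-chromen-4-one | C=CCc1c(OCOC)cc(OCOC)c2c(=O)c(OCOC)c(-c3ccc(OC)cc3)oc12 | intermediate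
15 | 8-(2,3-dihydroxypropyl)-3,5,7-tris(methoxymethoxy)-2-(4-methoxyphenyl)-4H-chromen-4-one (racemic) | OCC(O)Cc1c(OCOC)cc(OCOC)c2c(=O)c(OCOC)c(-c3ccc(OC)cc3)oc12 | intermediate (not isolated)
16 | 2-[3,5,7-tris(methoxymethoxy)-2-(4-methoxyphenyl)-4-oxo-4H-chromen-8-yl]acetaldehyde | O=CCc1c(OCOC)cc(OCOC)c2c(=O)c(OCOC)c(-c3ccc(OC)cc3)oc12 | intermediate
17 | isopropenylmagnesium bromide | C=C(C)[Mg]Br | starting material
18 | 8-(2-hydroxy-3-methylbut-3-en-1-yl)-3,5,7-tris(methoxymethoxy)-2-(4-methoxyphenyl)-4H-chromen-4-one (racemic) | C=C(C)C(O)Cc1c(OCOC)cc(OCOC)c2c(=O)c(OCOC)c(-c3ccc(OC)cc3)oc12 | intermediate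
19 | 8-(3-methyl-2-oxobut-3-en-1-yl)-3,5,7-tris(methoxymethoxy)-2-(4-methoxyphenyl)-4H-chromen-4-one | C=C(C)C(=O)Cc1c(OCOC)cc(OCOC)c2c(=O)c(OCOC)c(-c3ccc(OC)cc3)oc12 | intermediate
20 | 8-[(2S)-2-hydroxy-3-methylbut-3-en-1-yl]-3,5,7-tris(methoxymethoxy)-2-(4-methoxyphenyl)-4H-chromen-4-one | C=C(C)[C@@H](O)Cc1c(OCOC)cc(OCOC)c2c(=O)c(OCOC)c(-c3ccc(OC)cc3)oc12 | intermediate
21 | 3,5,7-trihydroxy-8-[(2S)-2-hydroxy-3-methylbut-3-en-1-yl]-2-(4-methoxyphenyl)-4H-chromen-4-one | C=C(C)[C@@H](O)Cc1c(O)cc(O)c2c(=O)c(O)c(-c3ccc(OC)cc3)oc12 | target

## Step count and least certain steps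

Total step count: 14. Longest linear sequence: 14 steps (1 → 21); 3, 7 and 17 enter as purchased reagents.

Step 7 (key step, proposed new method).
- **What may go wrong:** the carbene adduct of the α-aryloxy aldehyde may expel the ring A aryloxide before it cyclises. The amine may enolise that aldehyde and divert material into the five-ring aldol. The crowded ring A formyl group may react too slowly, so that these diversions and retro-benzoin equilibration dominate.
- **Fallback (known chemistry):** it sets out from 10 and comes back at 13. SmI2 (2.5 equiv, THF, t-BuOH, −78 °C) couples the two formyl groups reductively in a pinacol cyclisation, without base or carbene, to 8-allyl-5,7-bis(methoxymethoxy)-2-(4-methoxyphenyl)chromane-3,4-diol F1. Oxidation of both carbinols with IBX in DMSO, a reagent that does not cleave 1,2-diols, then leads through 11 and 12 to 13.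

Step 6.
- **What may go wrong:** the α-aryl-α-aryloxy aldehyde may hydrate, enolise or autoxidise during the double oxidation. A half-oxidised hydroxy aldehyde may close to a lactol and be oxidised on to a lactone.
- **Fallback:** it sets out from 9 and comes back at 10. MnO2 (CH2Cl2, rt) oxidises only the benzylic alcohol and gives 3-allyl-2-[2-hydroxy-1-(4-methoxyphenyl)ethoxy]-4,6-bis(methoxymethoxy)benzaldehyde F2, which can be purified and stored. The remaining primary alcohol is oxidised separately under Parikh–Doering conditions (SO3·pyridine, DMSO, iPr2NEt, 0 °C) immediately before the carbene step, so the fragile formyl group is made last and alone.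

Step 11.
- **What may go wrong:** the Grignard reagent may deprotonate the acidic arylacetaldehyde instead of adding, or may add to the C4 carbonyl.
- **Fallback:** it sets out from 16 and comes back at 18. Nozaki–Hiyama–Kishi coupling with 2-bromopropene (CrCl2, catalytic NiCl2, DMF, rt) uses a non-basic organochromium nucleophile that is selective for aldehydes. This fallback makes no new compound (F0).

Step 13.
- **What may go wrong:** facial selectivity may be poor, because the C1'' methylene carries a bulky, Lewis-basic chromone that can bind the catalyst or blur the size difference between the two ketone substituents; conjugate reduction may also compete.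

Step 14.
- **What may go wrong:** under protic acid the C7 phenol may add to the protonated alkene and close an ether ring, the allylic alcohol may solvolyse, or the non-chelated O7 acetal may cleave incompletely at the mild acidity chosen.
- **Fallback:** it sets out from 20 and comes back at 21. TMSOTf and 2,2'-bipyridyl (MeCN, 0 °C → rt) exchange the acetals for silyl groups without free protic acid and give 2-(4-methoxyphenyl)-8-[(2S)-3-methyl-2-(trimethylsilyloxy)but-3-en-1-yl]-3,5,7-tris(trimethylsilyloxy)-4H-chromen-4-one F3 (not isolated). Water at neutral pH then hydrolyses the silyl ethers to 21.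

## Further compounds

F1 | step 7 | 8-allyl-5,7-bis(methoxymethoxy)-2-(4-methoxyphenyl)chromane-3,4-diol (racemic diastereomer mixture) | C=CCc1c(OCOC)cc(OCOC)c2c1OC(c1ccc(OC)cc1)C(O)C2O
F2 | step 6 | 3-allyl-2-[2-hydroxy-1-(4-methoxyphenyl)ethoxy]-4,6-bis(methoxymethoxy)benzaldehyde (racemic) | C=CCc1c(OCOC)cc(OCOC)c(C=O)c1OC(CO)c1ccc(OC)cc1
F0 | step 11 | none | none
F3 | step 14 | 2-(4-methoxyphenyl)-8-[(2S)-3-methyl-2-(trimethylsilyloxy)but-3-en-1-yl]-3,5,7-tris(trimethylsilyloxy)-4H-chromen-4-one | C=C(C)[C@@H](O[Si](C)(C)C)Cc1c(O[Si](C)(C)C)cc(O[Si](C)(C)C)c2c(=O)c(O[Si](C)(C)C)c(-c3ccc(OC)cc3)oc12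
A1 | alternative 1 | 8-[(2S)-2-(tert-butyldimethylsilyloxy)-3-methylbut-3-en-1-yl]-5,7-dihydroxy-3-(methoxymethoxy)-2-(4-methoxyphenyl)-4H-chromen-4-one | C=C(C)[C@@H](O[Si](C)(C)C(C)(C)C)Cc1c(O)cc(O)c2c(=O)c(OCOC)c(-c3ccc(OC)cc3)oc12
A2 | alternative 1 | 3-(methoxymethoxy)-2-(4-methoxyphenyl)-5-(phenylsulfinyl)-4H-pyran-4-one (racemic at sulfur) | COCOc1c(-c2ccc(OC)cc2)occ(S(=O)c2ccccc2)c1=O
A3 | alternative 1 | (3S)-3-(tert-butyldimethylsilyloxy)-8-methoxy-2-methyl-6,8-bis(trimethylsilyloxy)octa-1,5,7-triene (alkene geometry not specified) | C=C(C)[C@@H](O[Si](C)(C)C(C)(C)C)CC=C(O[Si](C)(C)C)C=C(OC)O[Si](C)(C)C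
A4 | alternative 2 | 2-[(2S)-2-(tert-butyldimethylsilyloxy)-3-methylbut-3-en-1-yl]-5-ethoxy-3-(triisopropylsilyloxy)phenol | C=C(C)[C@@H](O[Si](C)(C)C(C)(C)C)Cc1c(O)cc(OCC)cc1O[Si](C(C)C)(C(C)C)C(C)C
A5 | alternative 2 | (3S)-3-(tert-butyldimethylsilyloxy)-2-methyl-6-(triisopropylsilyloxy)hex-1-en-5-yne | C=C(C)[C@@H](O[Si](C)(C)C(C)(C)C)CC#CO[Si](C(C)C)(C(C)C)C(C)C
A6 | alternative 2 | 3-ethoxycyclobut-2-en-1-one | CCOC1=CC(=O)C1
A7 | alternative 3 | 8-[(2S)-2-hydroxy-3-methylbut-3-en-1-yl]-3,5,7-tris(methoxymethoxy)-2-(4-methoxyphenyl)-4H-chromen-4-one (identical with 20) | C=C(C)[C@@H](O)Cc1c(OCOC)cc(OCOC)c2c(=O)c(OCOC)c(-c3ccc(OC)cc3)oc12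
A8 | alternative 3 | (4S,5S)-4,5-dicyclohexyl-2-{[3,5,7-tris(methoxymethoxy)-2-(4-methoxyphenyl)-4-oxo-4H-chromen-8-yl]methyl}-1,3,2-dioxaborolane | COCOc1cc(OCOC)c2c(=O)c(OCOC)c(-c3ccc(OC)cc3)oc2c1CB4O[C@@H](C5CCCCC5)[C@H](C5CCCCC5)O4
A9 | alternative 3 | (4S,5S)-2-{(1R)-1-chloro-2-[3,5,7-tris(methoxymethoxy)-2-(4-methoxyphenyl)-4-oxo-4H-chromen-8-yl]ethyl}-4,5-dicyclohexyl-1,3,2-dioxaborolane | COCOc1cc(OCOC)c2c(=O)c(OCOC)c(-c3ccc(OC)cc3)oc2c1C[C@H](Cl)B4O[C@@H](C5CCCCC5)[C@H](C5CCCCC5)O4
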